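## Analysis of the target

The target is a dimer of two arctigenin-type lignan units: two γ-butyrolactones, each with a 3,4-dimethoxybenzyl group on C4 and a second benzyl group on C3, joined through a diaryl ether. Ring A, the benzyl ring on C3 of the first lactone (lactone A), has its benzylic carbon at C1, a methoxy group at C3 and the ether oxygen at C4. Ring B, on C3 of the second lactone (lactone B), has its benzylic carbon at C1, the ether oxygen at C3, a free hydroxyl at C4 and a methoxy group at C5. The four stereocentres, C3 and C4 of each lactone, are all S; within each ring the benzyl groups are trans, the thermodynamically preferred arrangement, but the two pairs are too far apart to direct each other, so each needs absolute control. The sensitive sites are the enolisable C3–H next to each lactone carbonyl, the lactones themselves towards nucleophiles and hydride, and the electron-rich phenol of ring B; with six aryl methyl ethers present, the one free hydroxyl cannot be unmasked by a late demethylation. The difficulty lies in the unsymmetrical diaryl ether between two electron-rich, ortho-oxygenated rings, and in building the same stereodefined lactone twice and joining the copies without loss of configuration. The feature used here is the pattern of ring A: C2(H)–C3(O)–C4(OAr) has the oxidation pattern of an aryloxyacetone, CH3–C(=O)–CH2–OAr, and C5(H)–C6(H)–C1(CH2R) that of an ethynyl ketone, HC≡C–C(=O)–CH2R. Ring A can therefore be made last, from two open-chain three-carbon units that are each attached beforehand to one finished lactone.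

## Retrosynthetic reasoning

The last operations concern the oxygen substituents only. Target 32 comes from benzyl ether 31 by hydrogenolysis, and 31 from phenol 30 by O-methylation at C3 of ring A. A benzyl group on O4 of ring B marks, from the start, the one oxygen that must end as a free hydroxyl; its removal touches neither the lactones nor the diaryl ether.

Phenol 30 is cut across ring A at C4–C5 and C1–C2, giving enol ether 19 and ynone 27. This cut passes through no stereocentre and divides the molecule into two halves of similar size, each a complete trans lactone. The ether oxygen stays on the ring B half as part of an aryloxyacetone unit, so no aryl–oxygen bond has to be made between two electron-rich arenes. In the forward direction the oxygen-bearing carbon of 19 must add to the terminal alkyne carbon of 27 under a Lewis acid, and the methyl ketone must then close onto the former ynone carbonyl, lose water and aromatise. The position of the enol double bond in 19 decides that the ether oxygen ends para, not ortho, to the benzylic carbon.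

Enol ether 19 is the silyl enol ether of ketone 18, and 18 is traced to methallyl ether 16 by cleavage of the C=CH2 bond. The methallyl group is a masked acetonyl group: unlike a ketone it survives the hydride, bromination and enolate steps that precede it, and it saves a protection and deprotection pair on the ring B oxygen.

Lactone 16 is cut at the C3–CH2 bond into lithium enolate 15, made from lactone 8, and benzylic bromide 14. Alkylation anti to the C4 substituent gives the trans lactone, so the C3 centre is derived from the C4 centre. Bromide 14 comes through alcohol 13 and aldehyde 12 from phenol 10 and methallyl chloride 11, and 10 from 5-hydroxyvanillin 9; the two hydroxyls of 9 are told apart by their acidity.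

Ynone 27 is cut at the bond between the carbonyl and the alkyne, giving Weinreb amide 24 and ethynylmagnesium bromide 25. Amide 24 comes from acid 23 and ester 22, and 22 from the same lactone 8, through its sodium enolate 21, by alkylation with tert-butyl bromoacetate 20. The two-carbon arm supplies C1 of ring A and its benzylic CH2.

Lactone 8, used twice, comes from ester 7 by loss of the ethoxycarbonyl group. Ester 7 is cut at the aryl–CH2 bond into the cyclopropane-fused lactone 5 and aryl Grignard reagent 6, and 5 is assembled from (S)-epichlorohydrin 1 and diethyl malonate 2. All four stereocentres of the target thus descend from the one centre of 1.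

## Alternatives that were turned down

Alternative 1: The disconnection is the C4–CH2O bond of each lactone, traced to a [2,3]-sigmatropic shift. In the forward direction, tin–lithium exchange on the bis(stannylmethyl) ether A2 releases two α-alkoxy carbanions, which rearrange (Still–Wittig) to the bis(homoallylic alcohol) A1. In A2 the two carbinol carbons are the benzylic carbons of rings A and B and carry (Z)-allyl groups.
- For it: both C4 centres arise in one operation by 1,3-transfer of carbinol chirality. The (Z) geometry forces the transition state with the carbinol hydrogen inside, so one configuration and an (E)-alkene are expected. The diaryl ether can be made at the outset from simple aldehydes.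
- Against it: A1 contains neither lactone carbonyl carbon nor the C3 centres. Each styrene must take up a carboxyl carbon at the carbon remote from the arene, against the usual regiochemistry, and this must be done twice. The carbinols of A2 are benzylic as well as allylic, which favours the competing [1,2]-shift through a radical pair. Two enantioselective reductions, two (Z)-selective semihydrogenations and two equivalents of organotin precede the key step.
- Comparison: it is the stronger plan on one point, since its key step has close precedent and creates stereocentres, whereas the chosen key step creates none. The chosen route in return takes all four stereocentres from one building block, 8, made in three steps, and needs only two steps after the key step, where this alternative would need well over twenty in all.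

Alternative 2: The disconnection is the ring O–C5 bond of each lactone, traced to an oxetane. In the forward direction a chiral BINOL-derived phosphoric acid activates each oxetane of the achiral bis(malonic acid) A4, and a carboxyl oxygen attacks one of the two enantiotopic oxetane CH2 groups (5-exo-tet), giving the bis(lactone) A3.
- For it: absolute control comes from a catalyst acting on an achiral precursor, either enantiomer is equally accessible, and both lactone rings form in one step. Desymmetrising two identical units in one molecule amplifies the enantiomeric purity of the homochiral product.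
- Against it: A3 has a CH2OH group where the target has the 3,4-dimethoxybenzyl group, and a CO2H group on each C3. Two decarboxylations, two activations and two C(sp3)–C(sp2) couplings next to base-sensitive lactones would follow. The malonic acid groups of A4 are acidic enough to open the oxetane without the catalyst, a racemic background reaction, and the heterochiral diastereomer forms as well. A4 also needs two quaternary malonate centres carrying oxetan-3-yl groups.
- Comparison: it is stronger on the origin of chirality, a catalyst instead of the chiral pool. The chosen route offers a key step after which the carbon skeleton is complete, and both enantiomers of 1 are cheap, so the chiral-pool origin costs little.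

Alternative 3: The disconnection is the aryl–CH2 bond of both 3,4-dimethoxybenzyl groups together with both C3–CH2 bonds. In the forward direction two equivalents of 6 open two molecules of 5 under copper catalysis, and the two ester-stabilised enolates are trapped in the same flask by the bis(benzyl bromide) A6, giving the bis(ester lactone) A5. Double dealkoxycarbonylation and hydrogenolysis would finish the synthesis.
- For it: it uses the same building blocks 5 and 6 as the present route, every reaction type is known, and four C–C bonds form in one operation. It would be shorter than the chosen route; on step economy and precedent it is the stronger plan.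
- Against it: five components must combine in a fixed ratio. Halomagnesium enolates of this β-dicarbonyl type are sluggish towards benzyl halides and may need a change of counter-ion, which invites O-alkylation and proton transfer. Each incomplete event leaves mono-alkylated material that resembles the product. A6 is an electron-rich, doubly benzylic bromide whose para-aryloxy arm ionises easily, and making it requires an aryl–oxygen bond between two arenes.
- Comparison: the chosen strategy gives up some step economy. In return each half is purified as a single trans diastereomer before the union, no aryl–oxygen coupling and no sensitive bis-electrophile is needed, and ring A emerges with a free hydroxyl at C3, distinct from every other oxygen, which allows variation of that ether at the last stage. The dibromide chemistry is kept as the fallback for the key step.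

Key step: step 15

Remark on the chemistry: Grignard reagents 6 and 25 are counted as purchased THF solutions, and enol ether 19 is drawn as the (Z) isomer although either geometry would serve.

## Route

Step 1
Reactants: 1 (S)-epichlorohydrin; 2 diethyl malonate
Product: 5 ethyl (1R,5S)-2-oxo-3-oxabicyclo[3.1.0]hexane-1-carboxylate, via epoxide 3 (not isolated), via cyclopropylmethanol 4 (not isolated)
Conditions: NaOEt, EtOH, 0 °C → reflux
Reagents that add atoms: none
Why: The malonate anion opens the epoxide of 1 at its CH2 terminus, the alkoxide displaces chloride to give the new epoxide 3, and 3-exo-tet attack of the malonate carbanion on the epoxide CH gives cyclopropane 4, whose alkoxide lactonises onto the cis ester (known cyclopropanation–lactonisation of malonates with epichlorohydrin). The single inversion at the former C2 of 1 sets C5 of 5 as S, and C1 follows from the obligatory cis ring fusion.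

Step 2
Reactants: 5 ethyl (1R,5S)-2-oxo-3-oxabicyclo[3.1.0]hexane-1-carboxylate; 6 3,4-dimethoxyphenylmagnesium bromide
Product: 7 ethyl (4S)-4-(3,4-dimethoxybenzyl)-2-oxotetrahydrofuran-3-carboxylate (C3 epimers)
Conditions: CuI (10 mol%), THF, −30 → 0 °C; then 1 M HCl
Reagents that add atoms: none
Why: Copper-catalysed homoconjugate addition: the aryl group opens the doubly activated cyclopropane at its unsubstituted CH2 and releases the malonate-type enolate. C5 of 5 is not involved and becomes C4 (S) of 7; the C3 configuration is irrelevant because step 3 removes that centre.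

Step 3
Reactants: 7 ethyl (4S)-4-(3,4-dimethoxybenzyl)-2-oxotetrahydrofuran-3-carboxylate
Product: 8 (4S)-4-(3,4-dimethoxybenzyl)dihydrofuran-2(3H)-one
Conditions: LiCl, DMSO/H2O, 140 °C
Reagents that add atoms: none
Why: Krapcho dealkoxycarbonylation of the malonate-type ester; C4 carries no acidic hydrogen and keeps its configuration.

Step 4
Reactants: 9 5-hydroxyvanillin
Product: 10 4-(benzyloxy)-3-hydroxy-5-methoxybenzaldehyde
Conditions: BnBr (1.0 equiv), NaHCO3, NaI (cat.), DMF, 40 °C
Reagents that add atoms: benzyl bromide, BrCc1ccccc1
Why: Williamson etherification under a weak base: only the 4-OH, conjugated with the para formyl group and therefore the more acidic phenol, is ionised and alkylated.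

Step 5
Reactants: 10 4-(benzyloxy)-3-hydroxy-5-methoxybenzaldehyde; 11 3-chloro-2-methylprop-1-ene (methallyl chloride)
Product: 12 4-(benzyloxy)-3-methoxy-5-[(2-methylprop-2-en-1-yl)oxy]benzaldehyde
Conditions: K2CO3, KI (cat.), DMF, 60 °C
Reagents that add atoms: none
Why: Williamson etherification of the remaining phenol with an allylic chloride. The methallyl group is a latent acetonyl group that withstands hydride, bromination and enolate chemistry.

Step 6
Reactants: 12 4-(benzyloxy)-3-methoxy-5-[(2-methylprop-2-en-1-yl)oxy]benzaldehyde
Product: 13 {4-(benzyloxy)-3-methoxy-5-[(2-methylprop-2-en-1-yl)oxy]phenyl}methanol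
Conditions: NaBH4, MeOH, 0 °C
Reagents that add atoms: none
Why: Hydride reduction of an aromatic aldehyde; the ethers and the isolated alkene are inert.

Step 7
Reactants: 13 {4-(benzyloxy)-3-methoxy-5-[(2-methylprop-2-en-1-yl)oxy]phenyl}methanol
Product: 14 2-(benzyloxy)-5-(bromomethyl)-1-methoxy-3-[(2-methylprop-2-en-1-yl)oxy]benzene
Conditions: CBr4, PPh3, CH2Cl2, 0 °C
Reagents that add atoms: tetrabromomethane, BrC(Br)(Br)Br
Why: Appel bromination of a benzylic alcohol under neutral conditions, so that no HBr adds to the 1,1-disubstituted alkene.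

Step 8
Reactants: 8 (4S)-4-(3,4-dimethoxybenzyl)dihydrofuran-2(3H)-one; 14 2-(benzyloxy)-5-(bromomethyl)-1-methoxy-3-[(2-methylprop-2-en-1-yl)oxy]benzene
Product: 16 (3S,4S)-3-{4-(benzyloxy)-3-methoxy-5-[(2-methylprop-2-en-1-yl)oxy]benzyl}-4-(3,4-dimethoxybenzyl)dihydrofuran-2(3H)-one, via lithium enolate 15 (not isolated)
Conditions: LiN(SiMe3)2, THF, −78 °C; then 14, −78 → −30 °C
Reagents that add atoms: none
Why: Enolate alkylation of a 4-substituted butyrolactone: the bromide approaches the face of enolate 15 opposite the C4 arylmethyl group, which sets C3 trans to C4, that is (3S,4S). This is the standard entry to trans-dibenzylbutyrolactones.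

Step 9
Reactants: 16 (3S,4S)-3-{4-(benzyloxy)-3-methoxy-5-[(2-methylprop-2-en-1-yl)oxy]benzyl}-4-(3,4-dimethoxybenzyl)dihydrofuran-2(3H)-one
Product: 18 (3S,4S)-3-[4-(benzyloxy)-3-methoxy-5-(2-oxopropoxy)benzyl]-4-(3,4-dimethoxybenzyl)dihydrofuran-2(3H)-one, via diol 17 (not isolated)
Conditions: K2OsO4·2H2O (2 mol%), NaIO4, 2,6-lutidine, dioxane/H2O, rt
Reagents that add atoms: sodium periodate, [Na+].[O-]I(=O)(=O)=O; water, O
Why: Lemieux–Johnson oxidation: the 1,1-disubstituted alkene is dihydroxylated to diol 17, which periodate cleaves to the methyl ketone and formaldehyde. The arenes, the benzyl ether and the lactone are not oxidised, and 2,6-lutidine keeps the medium near neutral so that C3 is not epimerised.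

Step 10
Reactants: 18 (3S,4S)-3-[4-(benzyloxy)-3-methoxy-5-(2-oxopropoxy)benzyl]-4-(3,4-dimethoxybenzyl)dihydrofuran-2(3H)-one
Product: 19 (3S,4S)-3-[4-(benzyloxy)-3-methoxy-5-{[(1Z)-2-(trimethylsilyloxy)prop-1-en-1-yl]oxy}benzyl]-4-(3,4-dimethoxybenzyl)dihydrofuran-2(3H)-one
Conditions: Me3SiOTf (1.2 equiv), Et3N, CH2Cl2, −20 → 0 °C; pentane extraction, used crude
Reagents that add atoms: trimethylsilyl trifluoromethanesulfonate, C[Si](C)(C)OS(=O)(=O)C(F)(F)F
Why: Soft enolisation with a silyl triflate and an amine is reversible and should give the more substituted enol ether on the side of the more acidic ArO–CH2 hydrogens; the ketone reacts well before the lactone. The (Z) isomer is expected to dominate, and the geometry is of no consequence because this carbon becomes part of the arene.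

Step 11
Reactants: 8 (4S)-4-(3,4-dimethoxybenzyl)dihydrofuran-2(3H)-one; 20 tert-butyl bromoacetate
Product: 22 tert-butyl 2-[(3S,4S)-4-(3,4-dimethoxybenzyl)-2-oxotetrahydrofuran-3-yl]acetate, via sodium enolate 21 (not isolated)
Conditions: NaN(SiMe3)2 (1.05 equiv), THF, −78 °C; then 20, −78 → −50 °C
Reagents that add atoms: none
Why: Enolate alkylation with a reactive α-bromo ester; the sodium enolate 21 is chosen because sodium enolates combine rapidly with bromoacetates at low temperature, and the electrophile approaches anti to the C4 substituent as in step 8, which gives the (3S,4S) trans lactone. The tert-butyl ester resists attack by the enolate.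

Step 12
Reactants: 22 tert-butyl 2-[(3S,4S)-4-(3,4-dimethoxybenzyl)-2-oxotetrahydrofuran-3-yl]acetate
Product: 23 2-[(3S,4S)-4-(3,4-dimethoxybenzyl)-2-oxotetrahydrofuran-3-yl]acetic acid
Conditions: CF3CO2H, Et3SiH, CH2Cl2, 0 °C → rt
Reagents that add atoms: none
Why: Acidolysis of the tert-butyl ester; the silane reduces the tert-butyl cation before it can alkylate the electron-rich dimethoxyphenyl ring. The lactone and the aryl methyl ethers are stable to the acid.

Step 13
Reactants: 23 2-[(3S,4S)-4-(3,4-dimethoxybenzyl)-2-oxotetrahydrofuran-3-yl]acetic acid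
Product: 24 2-[(3S,4S)-4-(3,4-dimethoxybenzyl)-2-oxotetrahydrofuran-3-yl]-N-methoxy-N-methylacetamide
Conditions: MeNHOMe·HCl, EDC·HCl, HOBt (cat.), N-methylmorpholine, CH2Cl2, 0 °C → rt
Reagents that add atoms: N,O-dimethylhydroxylamine hydrochloride, CNOC.Cl
Why: Carbodiimide-mediated amide formation to the Weinreb amide; the mild base does not epimerise C3.

Step 14
Reactants: 24 2-[(3S,4S)-4-(3,4-dimethoxybenzyl)-2-oxotetrahydrofuran-3-yl]-N-methoxy-N-methylacetamide; 25 ethynylmagnesium bromide
Product: 27 (3S,4S)-4-(3,4-dimethoxybenzyl)-3-(2-oxobut-3-yn-1-yl)dihydrofuran-2(3H)-one, via magnesium hemiaminal 26 (not isolated)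
Conditions: THF, −20 → 0 °C; then transfer into cold 1 M HCl
Reagents that add atoms: none
Why: Weinreb ketone synthesis: the chelated tetrahedral adduct 26 is stable until the quench, so no second addition occurs, and the weakly nucleophilic acetylide should spare the lactone at this temperature. The inverse acidic quench protonates the liberated amine before it can add to the ynone.

Step 15
Reactants: 19 (3S,4S)-3-[4-(benzyloxy)-3-methoxy-5-{[(1Z)-2-(trimethylsilyloxy)prop-1-en-1-yl]oxy}benzyl]-4-(3,4-dimethoxybenzyl)dihydrofuran-2(3H)-one; 27 (3S,4S)-4-(3,4-dimethoxybenzyl)-3-(2-oxobut-3-yn-1-yl)dihydrofuran-2(3H)-one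
Product: 30 (3S,4S)-3-{4-[2-(benzyloxy)-5-{[(3S,4S)-4-(3,4-dimethoxybenzyl)-2-oxotetrahydrofuran-3-yl]methyl}-3-methoxyphenoxy]-3-hydroxybenzyl}-4-(3,4-dimethoxybenzyl)dihydrofuran-2(3H)-one, via enedione 28 (not isolated), via aldol adduct 29 (not isolated)
Conditions: TiCl4 (1.5 equiv), CH2Cl2, −78 °C; aq. NaHCO3; then DBU, MeCN, 60 °C
Reagents that add atoms: none
Why: Proposed new method: TiCl4 binds the carbonyl oxygen of ynone 27, and enol ether 19 adds through its aryloxy-bearing carbon to the unsubstituted alkyne terminus (Mukaiyama–Michael addition), which forms C4–C5 and, after hydrolysis, gives enedione 28; the closest known reactions are the Lewis-acid-mediated conjugate additions of silyl enol ethers to alkynones and the [3+3] phenol syntheses in which acetone-type 1,3-bis-nucleophiles (β-keto esters, 1,3-bis(silyl enol ethers)) condense with alkynones or β-alkoxy enones, none of which has been run with an α-aryloxy enol ether and an unactivated methyl group. DBU then equilibrates the alkene geometry of 28 through its dienolate, and the enolate of the methyl ketone attacks the former ynone carbonyl in a 6-(enolexo)-exo-trig aldol addition that forms C1–C2 and closes ring A as carbinol 29. E1cB loss of water and enolisation then aromatise the ring to phenol 30, which makes the sequence irreversible. No new stereocentre survives, since the centres formed at C4 and C1 are lost on aromatisation; the four lactone centres lie outside the reacting system, and should C3 of either lactone epimerise under DBU the trans arrangement is the thermodynamic one. Three selectivities are needed. Addition in the 1,4-sense is favoured by the soft enol ether and the unhindered terminal β-carbon. Attack through the oxygenated carbon is fixed by the position of the double bond in 19. Closure by the methyl carbon, and not by the CH2 group between the ynone carbonyl and lactone A, is favoured because the methyl enolate is primary and unhindered, whereas the other mode would join a carbon carrying the lactone to a carbonyl flanked by the aryloxy-bearing carbon.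

Step 16
Reactants: 30 (3S,4S)-3-{4-[2-(benzyloxy)-5-{[(3S,4S)-4-(3,4-dimethoxybenzyl)-2-oxotetrahydrofuran-3-yl]methyl}-3-methoxyphenoxy]-3-hydroxybenzyl}-4-(3,4-dimethoxybenzyl)dihydrofuran-2(3H)-one
Product: 31 (3S,4S)-3-{4-[2-(benzyloxy)-5-{[(3S,4S)-4-(3,4-dimethoxybenzyl)-2-oxotetrahydrofuran-3-yl]methyl}-3-methoxyphenoxy]-3-methoxybenzyl}-4-(3,4-dimethoxybenzyl)dihydrofuran-2(3H)-one
Conditions: MeI, K2CO3, acetone, 50 °C
Reagents that add atoms: iodomethane, CI
Why: Williamson O-methylation; carbonate ionises only the phenol, so the lactone α-positions are not alkylated.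

Step 17
Reactants: 31 (3S,4S)-3-{4-[2-(benzyloxy)-5-{[(3S,4S)-4-(3,4-dimethoxybenzyl)-2-oxotetrahydrofuran-3-yl]methyl}-3-methoxyphenoxy]-3-methoxybenzyl}-4-(3,4-dimethoxybenzyl)dihydrofuran-2(3H)-one
Product: 32 (3S,4S)-3-{4-[5-{[(3S,4S)-4-(3,4-dimethoxybenzyl)-2-oxotetrahydrofuran-3-yl]methyl}-2-hydroxy-3-methoxyphenoxy]-3-methoxybenzyl}-4-(3,4-dimethoxybenzyl)dihydrofuran-2(3H)-one
Conditions: H2 (1 atm), 10% Pd/C, EtOAc/EtOH, rt
Reagents that add atoms: none
Why: Hydrogenolysis of the aryl benzyl ether; the diaryl ether, the lactones and the benzylic C–C bonds are not cleaved under these conditions.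

## Compound list

1 | (S)-epichlorohydrin, (2S)-2-(chloromethyl)oxirane | ClC[C@@H]1CO1 | starting material
2 | diethyl malonate | CCOC(=O)CC(=O)OCC | starting material
3 | diethyl 2-{[(2S)-oxiran-2-yl]methyl}propanedioate (epoxide, present as its enolate) | CCOC(=O)C(C[C@H]1CO1)C(=O)OCC | intermediate
4 | diethyl (2S)-2-(hydroxymethyl)cyclopropane-1,1-dicarboxylate (cyclopropylmethanol, present as its alkoxide) | CCOC(=O)C1(C[C@@H]1CO)C(=O)OCC | intermediate
5 | ethyl (1R,5S)-2-oxo-3-oxabicyclo[3.1.0]hexane-1-carboxylate | CCOC(=O)[C@@]12C[C@@H]1COC2=O | intermediate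
6 | 3,4-dimethoxyphenylmagnesium bromide | COc1ccc([Mg]Br)cc1OC | starting material
7 | ethyl (4S)-4-(3,4-dimethoxybenzyl)-2-oxotetrahydrofuran-3-carboxylate, C3 epimers | CCOC(=O)C1C(=O)OC[C@H]1Cc1ccc(OC)c(OC)c1 | intermediate
8 | (4S)-4-(3,4-dimethoxybenzyl)dihydrofuran-2(3H)-one | O=C1C[C@H](Cc2ccc(OC)c(OC)c2)CO1 | intermediate
9 | 5-hydroxyvanillin, 3,4-dihydroxy-5-methoxybenzaldehyde | O=Cc1cc(O)c(O)c(OC)c1 | starting material
10 | 4-(benzyloxy)-3-hydroxy-5-methoxybenzaldehyde | O=Cc1cc(O)c(OCc2ccccc2)c(OC)c1 | intermediate
11 | 3-chloro-2-methylprop-1-ene (methallyl chloride) | C=C(C)CCl | starting material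
12 | 4-(benzyloxy)-3-methoxy-5-[(2-methylprop-2-en-1-yl)oxy]benzaldehyde | O=Cc1cc(OCC(C)=C)c(OCc2ccccc2)c(OC)c1 | intermediate
13 | {4-(benzyloxy)-3-methoxy-5-[(2-methylprop-2-en-1-yl)oxy]phenyl}methanol | OCc1cc(OCC(C)=C)c(OCc2ccccc2)c(OC)c1 | intermediate
14 | 2-(benzyloxy)-5-(bromomethyl)-1-methoxy-3-[(2-methylprop-2-en-1-yl)oxy]benzene | BrCc1cc(OCC(C)=C)c(OCc2ccccc2)c(OC)c1 | intermediate
15 | lithium (4S)-4-(3,4-dimethoxybenzyl)-4,5-dihydrofuran-2-olate (lithium enolate of 8) | [Li+].[O-]C1=C[C@H](Cc2ccc(OC)c(OC)c2)CO1 | intermediate
16 | (3S,4S)-3-{4-(benzyloxy)-3-methoxy-5-[(2-methylprop-2-en-1-yl)oxy]benzyl}-4-(3,4-dimethoxybenzyl)dihydrofuran-2(3H)-one | C=C(C)COc1cc(C[C@@H]2C(=O)OC[C@H]2Cc2ccc(OC)c(OC)c2)cc(OC)c1OCc1ccccc1 | intermediate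
17 | (3S,4S)-3-[4-(benzyloxy)-3-(2,3-dihydroxy-2-methylpropoxy)-5-methoxybenzyl]-4-(3,4-dimethoxybenzyl)dihydrofuran-2(3H)-one, diol, carbinol centre undefined | CC(O)(CO)COc1cc(C[C@@H]2C(=O)OC[C@H]2Cc2ccc(OC)c(OC)c2)cc(OC)c1OCc1ccccc1 | intermediate
18 | (3S,4S)-3-[4-(benzyloxy)-3-methoxy-5-(2-oxopropoxy)benzyl]-4-(3,4-dimethoxybenzyl)dihydrofuran-2(3H)-one | CC(=O)COc1cc(C[C@@H]2C(=O)OC[C@H]2Cc2ccc(OC)c(OC)c2)cc(OC)c1OCc1ccccc1 | intermediate
19 | (3S,4S)-3-[4-(benzyloxy)-3-methoxy-5-{[(1Z)-2-(trimethylsilyloxy)prop-1-en-1-yl]oxy}benzyl]-4-(3,4-dimethoxybenzyl)dihydrofuran-2(3H)-one | C/C(O[Si](C)(C)C)=C/Oc1cc(C[C@@H]2C(=O)OC[C@H]2Cc2ccc(OC)c(OC)c2)cc(OC)c1OCc1ccccc1 | intermediate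
20 | tert-butyl bromoacetate | CC(C)(C)OC(=O)CBr | starting material
21 | sodium (4S)-4-(3,4-dimethoxybenzyl)-4,5-dihydrofuran-2-olate (sodium enolate of 8) | [Na+].[O-]C1=C[C@H](Cc2ccc(OC)c(OC)c2)CO1 | intermediate
22 | tert-butyl 2-[(3S,4S)-4-(3,4-dimethoxybenzyl)-2-oxotetrahydrofuran-3-yl]acetate | CC(C)(C)OC(=O)C[C@@H]1C(=O)OC[C@H]1Cc1ccc(OC)c(OC)c1 | intermediate
23 | 2-[(3S,4S)-4-(3,4-dimethoxybenzyl)-2-oxotetrahydrofuran-3-yl]acetic acid | OC(=O)C[C@@H]1C(=O)OC[C@H]1Cc1ccc(OC)c(OC)c1 | intermediate
24 | 2-[(3S,4S)-4-(3,4-dimethoxybenzyl)-2-oxotetrahydrofuran-3-yl]-N-methoxy-N-methylacetamide | CON(C)C(=O)C[C@@H]1C(=O)OC[C@H]1Cc1ccc(OC)c(OC)c1 | intermediate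
25 | ethynylmagnesium bromide | C#C[Mg]Br | starting material
26 | bromomagnesium alkoxide of the tetrahedral adduct of 24 and 25 (magnesium hemiaminal, new carbon undefined) | C#CC(O[Mg]Br)(N(C)OC)C[C@@H]1C(=O)OC[C@H]1Cc1ccc(OC)c(OC)c1 | intermediate
27 | (3S,4S)-4-(3,4-dimethoxybenzyl)-3-(2-oxobut-3-yn-1-yl)dihydrofuran-2(3H)-one | C#CC(=O)C[C@@H]1C(=O)OC[C@H]1Cc1ccc(OC)c(OC)c1 | intermediate
28 | (3S,4S)-3-{5-[2-(benzyloxy)-5-{[(3S,4S)-4-(3,4-dimethoxybenzyl)-2-oxotetrahydrofuran-3-yl]methyl}-3-methoxyphenoxy]-2,6-dioxohept-3-en-1-yl}-4-(3,4-dimethoxybenzyl)dihydrofuran-2(3H)-one (enedione, alkene geometry and aryloxy-bearing centre undefined) | CC(=O)C(C=CC(=O)C[C@@H]1C(=O)OC[C@H]1Cc1ccc(OC)c(OC)c1)Oc1cc(C[C@@H]2C(=O)OC[C@H]2Cc2ccc(OC)c(OC)c2)cc(OC)c1OCc1ccccc1 | intermediate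
29 | (3S,4S)-3-({4-[2-(benzyloxy)-5-{[(3S,4S)-4-(3,4-dimethoxybenzyl)-2-oxotetrahydrofuran-3-yl]methyl}-3-methoxyphenoxy]-1-hydroxy-5-oxocyclohex-2-en-1-yl}methyl)-4-(3,4-dimethoxybenzyl)dihydrofuran-2(3H)-one (aldol adduct, ring centres undefined) | O=C1CC(O)(C[C@@H]2C(=O)OC[C@H]2Cc2ccc(OC)c(OC)c2)C=CC1Oc1cc(C[C@@H]2C(=O)OC[C@H]2Cc2ccc(OC)c(OC)c2)cc(OC)c1OCc1ccccc1 | intermediate
30 | (3S,4S)-3-{4-[2-(benzyloxy)-5-{[(3S,4S)-4-(3,4-dimethoxybenzyl)-2-oxotetrahydrofuran-3-yl]methyl}-3-methoxyphenoxy]-3-hydroxybenzyl}-4-(3,4-dimethoxybenzyl)dihydrofuran-2(3H)-one | COc1ccc(C[C@@H]2COC(=O)[C@H]2Cc2ccc(Oc3cc(C[C@@H]4C(=O)OC[C@H]4Cc4ccc(OC)c(OC)c4)cc(OC)c3OCc3ccccc3)c(O)c2)cc1OC | intermediate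
31 | (3S,4S)-3-{4-[2-(benzyloxy)-5-{[(3S,4S)-4-(3,4-dimethoxybenzyl)-2-oxotetrahydrofuran-3-yl]methyl}-3-methoxyphenoxy]-3-methoxybenzyl}-4-(3,4-dimethoxybenzyl)dihydrofuran-2(3H)-one | COc1ccc(C[C@@H]2COC(=O)[C@H]2Cc2ccc(Oc3cc(C[C@@H]4C(=O)OC[C@H]4Cc4ccc(OC)c(OC)c4)cc(OC)c3OCc3ccccc3)c(OC)c2)cc1OC | intermediate
32 | (3S,4S)-3-{4-[5-{[(3S,4S)-4-(3,4-dimethoxybenzyl)-2-oxotetrahydrofuran-3-yl]methyl}-2-hydroxy-3-methoxyphenoxy]-3-methoxybenzyl}-4-(3,4-dimethoxybenzyl)dihydrofuran-2(3H)-one | COc1ccc(C[C@@H]2COC(=O)[C@H]2Cc2ccc(Oc3cc(C[C@@H]4C(=O)OC[C@H]4Cc4ccc(OC)c(OC)c4)cc(OC)c3O)c(OC)c2)cc1OC | target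

## Step count and risks

Total step count: 17 steps. Longest linear sequence: 10 steps (steps 4–10 and 15–17 from 9; equally steps 1–3, 11–14 and 15–17 from 1).

Least certain steps:

Step 15 (key step, proposed new method). The most likely failure is ring closure through the wrong enolate: the CH2 group between the ynone carbonyl and lactone A can also enolise and attack the acetyl carbonyl, which would close a regioisomeric arene. Further risks are chloride addition to, or oligomerisation of, the terminal ynone under TiCl4, 1,2-addition of the enol ether, and cleavage of the benzyl ether by the Lewis acid. The fallback uses known chemistry, makes the aryl–oxygen bond by nucleophilic aromatic substitution, sets out from 10 and rejoins the route at 31. Phenol 10 is arylated with 4-fluoro-3-methoxybenzaldehyde (K2CO3, DMF, 100 °C), the fluoride being activated by the para formyl group, to give 4-[2-(benzyloxy)-5-formyl-3-methoxyphenoxy]-3-methoxybenzaldehyde F1. Reduction with NaBH4 in MeOH/THF gives the diol {4-[2-(benzyloxy)-5-(hydroxymethyl)-3-methoxyphenoxy]-3-methoxyphenyl}methanol F2, and CBr4/PPh3 converts it into the dibromide 2-(benzyloxy)-5-(bromomethyl)-1-[4-(bromomethyl)-2-methoxyphenoxy]-3-methoxybenzene F3. Lactone 8 (2.2 equiv) is deprotonated with LiN(SiMe3)2 as in step 8, and two-fold alkylation of the resulting lithium enolate 15 with F3 (THF, −78 → −30 °C), anti to the C4 substituent at both lactones, gives 31 directly; step 17 then completes the synthesis.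

Step 10. Enolisation may occur in part towards the methyl group; the terminal enol ether so formed would lead in step 15 to the isomer with the ether oxygen ortho to the benzylic carbon. The trimethylsilyl enol ether may also hydrolyse during isolation. The fallback sets out from 18 and rejoins at 30 without a preformed enol ether. Ketone 18 and ynone 27 are combined directly with K3PO4 in MeCN (rt → 60 °C), so that the reversibly formed, more stable enolate on the aryloxy side undergoes the conjugate addition and the same base drives the aldol condensation through 28 and 29. This fallback makes no new compound (F0).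

Step 14. The amine released on work-up may add to the terminal ynone, the ynone may oligomerise under the basic magnesium salts, or the acetylide may attack the lactone carbonyl. The fallback sets out from 23 and rejoins at 27. Acid 23 is converted with oxalyl chloride and catalytic DMF into 2-[(3S,4S)-4-(3,4-dimethoxybenzyl)-2-oxotetrahydrofuran-3-yl]acetyl chloride F4, which is coupled with tributyl(ethynyl)stannane under PdCl2(PPh3)2 catalysis (Stille acylation, toluene, 60 °C) to give 27 under neutral, non-nucleophilic conditions.

Step 1. Enantiomeric purity may be partly lost, because direct displacement of chloride competes with opening of the epoxide and leads to the mirror-image lactone; since two lactone units are joined in step 15, the minor enantiomer would appear later as a diastereomer. The fallback sets out from 2 and rejoins at 5. The sodium enolate of 2 (NaH, THF, 0 °C → reflux) is alkylated with (R)-glycidyl trifluoromethanesulfonate F5, made from (S)-glycidol with trifluoromethanesulfonic anhydride and 2,6-lutidine. Here the sulfonate is displaced far faster than the epoxide is opened, so the same epoxide 3 forms by a single pathway and continues through 4 to 5.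

## Further compounds

F1 | step 15 | 4-[2-(benzyloxy)-5-formyl-3-methoxyphenoxy]-3-methoxybenzaldehyde | O=Cc1ccc(Oc2cc(C=O)cc(OC)c2OCc2ccccc2)c(OC)c1
F2 | step 15 | {4-[2-(benzyloxy)-5-(hydroxymethyl)-3-methoxyphenoxy]-3-methoxyphenyl}methanol | OCc1ccc(Oc2cc(CO)cc(OC)c2OCc2ccccc2)c(OC)c1
F3 | step 15 | 2-(benzyloxy)-5-(bromomethyl)-1-[4-(bromomethyl)-2-methoxyphenoxy]-3-methoxybenzene | BrCc1ccc(Oc2cc(CBr)cc(OC)c2OCc2ccccc2)c(OC)c1
F0 | step 10 | none | none
F4 | step 14 | 2-[(3S,4S)-4-(3,4-dimethoxybenzyl)-2-oxotetrahydrofuran-3-yl]acetyl chloride | ClC(=O)C[C@@H]1C(=O)OC[C@H]1Cc1ccc(OC)c(OC)c1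
F5 | step 1 | (R)-glycidyl trifluoromethanesulfonate, [(2R)-oxiran-2-yl]methyl trifluoromethanesulfonate | FC(F)(F)S(=O)(=O)OC[C@H]1CO1
A1 | alternative 1 | bis(homoallylic alcohol) with (E)-styrenes, ring B phenol as benzyl ether | COc1ccc(C[C@H](CO)/C=C/c2ccc(Oc3cc(/C=C/[C@@H](CO)Cc4ccc(OC)c(OC)c4)cc(OC)c3OCc3ccccc3)c(OC)c2)cc1OC
A2 | alternative 1 | bis(tributylstannylmethyl) ether of the (R,R)-bis[(Z)-allylic] benzylic diol | COc1ccc(C/C=C\[C@@H](OC[Sn](CCCC)(CCCC)CCCC)c2ccc(Oc3cc([C@H](OC[Sn](CCCC)(CCCC)CCCC)/C=C\Cc4ccc(OC)c(OC)c4)cc(OC)c3OCc3ccccc3)c(OC)c2)cc1OC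
A3 | alternative 2 | bis(3-carboxy-4-hydroxymethyl lactone), one C3 diastereomer, ring B phenol as benzyl ether | OC[C@@H]1COC(=O)[C@@]1(C(=O)O)Cc1ccc(Oc2cc(C[C@]3(C(=O)O)C(=O)OC[C@H]3CO)cc(OC)c2OCc2ccccc2)c(OC)c1
A4 | alternative 2 | 2-{4-[2-(benzyloxy)-5-[2,2-dicarboxy-2-(oxetan-3-yl)ethyl]-3-methoxyphenoxy]-3-methoxybenzyl}-2-(oxetan-3-yl)propanedioic acid (achiral) | OC(=O)C(Cc1ccc(Oc2cc(CC(C(=O)O)(C(=O)O)C3COC3)cc(OC)c2OCc2ccccc2)c(OC)c1)(C(=O)O)C1COC1
A5 | alternative 3 | bis(3-ethoxycarbonyl lactone), ring B phenol as benzyl ether | COc1ccc(C[C@@H]2COC(=O)[C@@]2(C(=O)OCC)Cc2ccc(Oc3cc(C[C@]4(C(=O)OCC)C(=O)OC[C@H]4Cc4ccc(OC)c(OC)c4)cc(OC)c3OCc3ccccc3)c(OC)c2)cc1OC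
A6 | alternative 3 | 2-(benzyloxy)-5-(bromomethyl)-1-[4-(bromomethyl)-2-methoxyphenoxy]-3-methoxybenzene | BrCc1ccc(Oc2cc(CBr)cc(OC)c2OCc2ccccc2)c(OC)c1
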